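**Retrosynthetic overview**
1. Pyran ring (closed last): O2–C3 bond by base-catalysed 6-endo-dig oxa-Michael addition of the C1 hydroxyl onto a 3-(enynyl)cyclohex-2-enone.
2. Key union: the C4a–C4 (sp2–sp) bond by visible-light copper-acetylide coupling of a β-iodocyclohexenone with the side-chain enyne.
3. Carbocycle (closed second): γ-lactone → cyclohexane-1,3-dione by intramolecular Claisen condensation (C5–C4a) → β-iodoenone. Before that, C8a–C1 by trans aldol of the lactone dianion with formaldehyde, and C7 by chelation-controlled Grignard addition to an α-hydroxy methyl ketone from L-malic acid (C8).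
4. Side chain: L-isoleucine (C4', C5') → α-hydroxy Weinreb amide → diynone → chelation-controlled MeMgBr addition (C3') → hydroxyl-directed trans-reduction to the E-enyne.
5. Ring order: temporary γ-lactone → carbocycle → pyran.

Assumption: the SMILES is read as (7R,8S,8aS) in the bicycle and (1E,3R,4S,5S) in the side chain; atom labels C1–C8a and C1'–C7' follow the isochromenone numbering of the target; the L-malic acid acetonide is bought (it is also made in one step from L-malic acid and 2,2-dimethoxypropane).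

**Route**

Step 1
Reactants: 1 (4S)-2,2-dimethyl-5-oxo-1,3-dioxolane-4-acetic acid (L-malic acid acetonide)
Product: 3 (3S)-3-hydroxy-4-oxopentanoic acid, via hydroxy Weinreb amide 2 (not isolated)
Conditions: MeNHOMe·HCl (1.2 eq), i-PrMgCl (3.5 eq), THF, −20 °C; then MeMgBr (3 eq), −20 → 0 °C; 1 M HCl
Reagents that add atoms: methylmagnesium bromide, C[Mg]Br; N,O-dimethylhydroxylamine hydrochloride, CNOC.Cl (its atoms stay in 2 only)
Why: The magnesium amide of MeNHOMe attacks only the activated dioxolanone carbonyl (in-flask Weinreb amide formation, the carboxylate being self-protected as its magnesium salt) and MeMgBr then gives the methyl ketone through the chelated tetrahedral adduct (Weinreb ketone synthesis), leaving the C8 stereocenter bought with L-malic acid untouched.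

Step 2
Reactants: 3 (3S)-3-hydroxy-4-oxopentanoic acid
Product: 5 (4S,5S)-4-hydroxy-5-methyl-5-(prop-1-en-2-yl)oxolan-2-one, via dihydroxy acid 4 (not isolated)
Conditions: CH2=C(CH3)MgBr (4 eq), THF, −78 → −20 °C; then 1 M HCl to pH 2–3, 0 °C → rt
Reagents that add atoms: isopropenylmagnesium bromide, CC(=C)[Mg]Br
Why: Grignard 1,2-addition under Cram chelate control — magnesium bridges the ketone oxygen and the C8 alkoxide, so the isopropenyl group (a masked acetyl, future C6/C5) enters anti to the CH2CO2 arm and sets C7 — followed by acid-induced lactonization of the tertiary γ-hydroxy acid.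

Step 3
Reactants: 5 (4S,5S)-4-hydroxy-5-methyl-5-(prop-1-en-2-yl)oxolan-2-one
Product: 6 (3S,4S,5S)-4-hydroxy-3-(hydroxymethyl)-5-methyl-5-(prop-1-en-2-yl)oxolan-2-one
Conditions: LiN(i-Pr)2 (2.3 eq), THF, −78 → −40 °C; CH2O (gas, from cracked paraformaldehyde), −78 °C; NH4Cl
Reagents that add atoms: formaldehyde, C=O
Why: Aldol addition of the alkoxide–enolate dianion of a β-hydroxy-γ-lactone (Fráter–Seebach type) to formaldehyde, which enters anti to the neighbouring C8 alkoxide (the face that also carries only the small C7 methyl) and so sets C8a trans to the C8 oxygen.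

Step 4
Reactants: 6 (3S,4S,5S)-4-hydroxy-3-(hydroxymethyl)-5-methyl-5-(prop-1-en-2-yl)oxolan-2-one
Product: 7 (3S,4S,5S)-5-methyl-5-(prop-1-en-2-yl)-4-(triethylsilyloxy)-3-[(triethylsilyloxy)methyl]oxolan-2-one
Conditions: Et3SiOTf (2.4 eq), 2,6-lutidine, CH2Cl2, −78 → 0 °C
Reagents that add atoms: triethylsilyl trifluoromethanesulfonate, CC[Si](CC)(CC)OS(=O)(=O)C(F)(F)F
Why: Silyl ether formation with a silyl triflate caps both hydroxyls so that only the methyl ketone is deprotonated in step 6; no stereocenter is touched.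

Step 5
Reactants: 7 (3S,4S,5S)-5-methyl-5-(prop-1-en-2-yl)-4-(triethylsilyloxy)-3-[(triethylsilyloxy)methyl]oxolan-2-one
Product: 8 (3S,4S,5R)-5-acetyl-5-methyl-4-(triethylsilyloxy)-3-[(triethylsilyloxy)methyl]oxolan-2-one
Conditions: O3, CH2Cl2–MeOH, −78 °C; Me2S
Reagents that add atoms: ozone, [O-][O+]=O
Why: Ozonolysis of the 1,1-disubstituted alkene with reductive work-up unmasks the acetyl group (the descriptor at C5 changes only because the priorities change).

Step 6
Reactants: 8 (3S,4S,5R)-5-acetyl-5-methyl-4-(triethylsilyloxy)-3-[(triethylsilyloxy)methyl]oxolan-2-one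
Product: 10 (4S,5S,6R)-6-hydroxy-3-iodo-6-methyl-5-(triethylsilyloxy)-4-[(triethylsilyloxy)methyl]cyclohex-2-en-1-one, via cyclohexane-1,3-dione 9 (not isolated)
Conditions: LiN(SiMe3)2 (1.2 eq), THF, −78 → 0 °C; AcOH (1.3 eq), solvent switch to MeCN; Ph3P, I2, Et3N, rt
Reagents that add atoms: iodine, II
Why: Intramolecular Claisen condensation (Baker–Venkataraman-type O-to-C acyl transfer): the kinetic methyl ketone enolate attacks the lactone carbonyl, the tertiary alkoxide leaves, and the 1,3-dione is converted into the β-iodoenone by Ph3P·I2 (Piers method), the phosphonium reacting at the enol oxygen remote from quaternary C7; the stereocenters are untouched.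

Step 7
Reactants: 11 L-isoleucine
Product: 12 (2S,3S)-2-hydroxy-3-methylpentanoic acid
Conditions: NaNO2, 1 M H2SO4, 0 °C → rt
Reagents that add atoms: water, O
Why: Diazotization with net retention (double inversion through the α-lactone), so both isoleucine stereocenters are carried over as C4' and C5'.

Step 8
Reactants: 12 (2S,3S)-2-hydroxy-3-methylpentanoic acid
Product: 13 (2S,3S)-2-hydroxy-N-methoxy-N,3-dimethylpentanamide
Conditions: MeNHOMe·HCl, EDC·HCl, HOBt, N-methylmorpholine, CH2Cl2, 0 °C → rt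
Reagents that add atoms: N,O-dimethylhydroxylamine hydrochloride, CNOC.Cl
Why: Carbodiimide amide coupling to the Weinreb amide; the α-hydroxy acid couples through its HOBt ester without epimerization.

Step 9
Reactants: 13 (2S,3S)-2-hydroxy-N-methoxy-N,3-dimethylpentanamide; 14 1,4-bis(trimethylsilyl)buta-1,3-diyne
Product: 16 (6S,7S)-6-hydroxy-7-methyl-1-(trimethylsilyl)nona-1,3-diyn-5-one, via lithium diynide 15 (not isolated)
Conditions: 14, MeLi·LiBr, THF, 0 °C → rt; added at −78 °C to 13 pre-treated with LiN(SiMe3)2 (1.0 eq); −78 → −20 °C; NH4Cl; used at once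
Reagents that add atoms: none
Why: Weinreb ketone synthesis with a lithium acetylide made by mono-desilylation of the bis-silyl diyne; the stable tetrahedral adduct prevents over-addition.

Step 10
Reactants: 16 (6S,7S)-6-hydroxy-7-methyl-1-(trimethylsilyl)nona-1,3-diyn-5-one
Product: 17 (5R,6S,7S)-5,7-dimethyl-1-(trimethylsilyl)nona-1,3-diyne-5,6-diol
Conditions: MeMgBr (3 eq), Et2O–CH2Cl2, −78 °C; NH4Cl
Reagents that add atoms: methylmagnesium bromide, C[Mg]Br
Why: Chelation-controlled (Cram cyclic model) 1,2-addition of the Grignard reagent to the α-alkoxido ynone: methyl attacks anti to the sec-butyl group and sets C3' as R.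

Step 11
Reactants: 17 (5R,6S,7S)-5,7-dimethyl-1-(trimethylsilyl)nona-1,3-diyne-5,6-diol
Product: 19 (3E,5R,6S,7S)-5,7-dimethylnon-3-en-1-yne-5,6-diol, via silyl enyne 18 (not isolated)
Conditions: NaAlH2(OCH2CH2OMe)2 (4 eq), THF, 0 °C → rt; Rochelle salt work-up; then K2CO3 (cat.), MeOH, rt
Reagents that add atoms: none
Why: Hydroxyl-directed trans-hydroalumination reduces only the propargylic alkyne to the E-alkene (the remote silyl alkyne is left), and methanolysis (protodesilylation) frees the terminal alkyne.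

Step 12
Reactants: 10 (4S,5S,6R)-6-hydroxy-3-iodo-6-methyl-5-(triethylsilyloxy)-4-[(triethylsilyloxy)methyl]cyclohex-2-en-1-one; 19 (3E,5R,6S,7S)-5,7-dimethylnon-3-en-1-yne-5,6-diol
Product: 20 (4S,5S,6R)-3-[(3E,5R,6S,7S)-5,6-dihydroxy-5,7-dimethylnon-3-en-1-yn-1-yl]-6-hydroxy-6-methyl-5-(triethylsilyloxy)-4-[(triethylsilyloxy)methyl]cyclohex-2-en-1-one
Conditions: CuCl (10 mol %), K2CO3 (2 eq), degassed MeCN, 450 nm LEDs, 25 °C, argon
Reagents that add atoms: none
Why: Proposed new method: a palladium-free, visible-light copper-acetylide Sonogashira-type coupling extended from aryl halides to a β-iodoenone and an unprotected enyne diol — the monovalent copper acetylide of 19 absorbs blue light, its long-lived excited state (about −2.0 V against SCE) transfers an electron to the iodoenone (a vinylogous acyl iodide, easier to reduce than an aryl iodide), iodide loss gives a σ-vinyl radical that is captured by the divalent copper acetylide, and reductive elimination from trivalent copper forms the C4a–C4 bond without touching the E-alkene or any stereocenter; the closest known reactions are the CuCl-photocatalysed Sonogashira coupling of aryl iodides and the thermal Castro–Stephens coupling.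

Step 13
Reactants: 20 (4S,5S,6R)-3-[(3E,5R,6S,7S)-5,6-dihydroxy-5,7-dimethylnon-3-en-1-yn-1-yl]-6-hydroxy-6-methyl-5-(triethylsilyloxy)-4-[(triethylsilyloxy)methyl]cyclohex-2-en-1-one
Product: 22 (7R,8S,8aS)-3-[(1E,3R,4S,5S)-3,4-dihydroxy-3,5-dimethylhept-1-en-1-yl]-7,8-dihydroxy-7-methyl-1,7,8,8a-tetrahydro-6H-isochromen-6-one (CNP0291643.14), via pentaol enynone 21 (not isolated)
Conditions: HF·pyridine, pyridine, THF, 0 °C → rt; NaHCO3 work-up; then DBU (0.2 eq), MeCN, 0 °C → rt
Reagents that add atoms: none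
Why: Fluoride desilylation, then base-catalysed 6-endo-dig 1,6-oxa-Michael addition (cycloisomerization) of the C1 hydroxyl to the alkyne terminus activated through the enone, with protonation at C4 giving the dienone enol ether; the C8 hydroxyl cannot compete (it would need a bridgehead alkene), and C8a keeps the trans arrangement set in step 3, which should also be the thermodynamic one under DBU.

**Compound list**
1 | (4S)-2,2-dimethyl-5-oxo-1,3-dioxolane-4-acetic acid (L-malic acid acetonide) | OC(=O)C[C@@H]1OC(C)(C)OC1=O | starting material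
2 | (3S)-3-hydroxy-4-[methoxy(methyl)amino]-4-oxobutanoic acid (chloromagnesium salt in the flask; not isolated) | CON(C)C(=O)[C@@H](O)CC(=O)O | intermediate
3 | (3S)-3-hydroxy-4-oxopentanoic acid | CC(=O)[C@@H](O)CC(=O)O | intermediate
4 | (3S,4S)-3,4-dihydroxy-4,5-dimethylhex-5-enoic acid (not isolated) | CC(=C)[C@](C)(O)[C@@H](O)CC(=O)O | intermediate
5 | (4S,5S)-4-hydroxy-5-methyl-5-(prop-1-en-2-yl)oxolan-2-one | CC(=C)[C@]1(C)OC(=O)C[C@@H]1O | intermediate
6 | (3S,4S,5S)-4-hydroxy-3-(hydroxymethyl)-5-methyl-5-(prop-1-en-2-yl)oxolan-2-one | CC(=C)[C@]1(C)OC(=O)[C@@H](CO)[C@@H]1O | intermediate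
7 | (3S,4S,5S)-5-methyl-5-(prop-1-en-2-yl)-4-(triethylsilyloxy)-3-[(triethylsilyloxy)methyl]oxolan-2-one | CC(=C)[C@]1(C)OC(=O)[C@@H](CO[Si](CC)(CC)CC)[C@@H]1O[Si](CC)(CC)CC | intermediate
8 | (3S,4S,5R)-5-acetyl-5-methyl-4-(triethylsilyloxy)-3-[(triethylsilyloxy)methyl]oxolan-2-one | CC(=O)[C@]1(C)OC(=O)[C@@H](CO[Si](CC)(CC)CC)[C@@H]1O[Si](CC)(CC)CC | intermediate
9 | (4R,5S,6S)-4-hydroxy-4-methyl-5-(triethylsilyloxy)-6-[(triethylsilyloxy)methyl]cyclohexane-1,3-dione (not isolated) | O=C1CC(=O)[C@](C)(O)[C@@H](O[Si](CC)(CC)CC)[C@@H]1CO[Si](CC)(CC)CC | intermediate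
10 | (4S,5S,6R)-6-hydroxy-3-iodo-6-methyl-5-(triethylsilyloxy)-4-[(triethylsilyloxy)methyl]cyclohex-2-en-1-one | IC1=CC(=O)[C@](C)(O)[C@@H](O[Si](CC)(CC)CC)[C@@H]1CO[Si](CC)(CC)CC | intermediate
11 | L-isoleucine | CC[C@H](C)[C@H](N)C(=O)O | starting material
12 | (2S,3S)-2-hydroxy-3-methylpentanoic acid | CC[C@H](C)[C@H](O)C(=O)O | intermediate
13 | (2S,3S)-2-hydroxy-N-methoxy-N,3-dimethylpentanamide | CC[C@H](C)[C@H](O)C(=O)N(C)OC | intermediate
14 | 1,4-bis(trimethylsilyl)buta-1,3-diyne | C[Si](C)(C)C#CC#C[Si](C)(C)C | starting material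
15 | lithium 4-(trimethylsilyl)buta-1,3-diyn-1-ide (not isolated) | [Li]C#CC#C[Si](C)(C)C | intermediate
16 | (6S,7S)-6-hydroxy-7-methyl-1-(trimethylsilyl)nona-1,3-diyn-5-one | CC[C@H](C)[C@H](O)C(=O)C#CC#C[Si](C)(C)C | intermediate
17 | (5R,6S,7S)-5,7-dimethyl-1-(trimethylsilyl)nona-1,3-diyne-5,6-diol | CC[C@H](C)[C@H](O)[C@](C)(O)C#CC#C[Si](C)(C)C | intermediate
18 | (3E,5R,6S,7S)-5,7-dimethyl-1-(trimethylsilyl)non-3-en-1-yne-5,6-diol (not isolated) | CC[C@H](C)[C@H](O)[C@](C)(O)/C=C/C#C[Si](C)(C)C | intermediate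
19 | (3E,5R,6S,7S)-5,7-dimethylnon-3-en-1-yne-5,6-diol | CC[C@H](C)[C@H](O)[C@](C)(O)/C=C/C#C | intermediate
20 | (4S,5S,6R)-3-[(3E,5R,6S,7S)-5,6-dihydroxy-5,7-dimethylnon-3-en-1-yn-1-yl]-6-hydroxy-6-methyl-5-(triethylsilyloxy)-4-[(triethylsilyloxy)methyl]cyclohex-2-en-1-one | CC[C@H](C)[C@H](O)[C@](C)(O)/C=C/C#CC1=CC(=O)[C@](C)(O)[C@@H](O[Si](CC)(CC)CC)[C@@H]1CO[Si](CC)(CC)CC | intermediate
21 | (4S,5S,6R)-3-[(3E,5R,6S,7S)-5,6-dihydroxy-5,7-dimethylnon-3-en-1-yn-1-yl]-5,6-dihydroxy-4-(hydroxymethyl)-6-methylcyclohex-2-en-1-one (not isolated) | CC[C@H](C)[C@H](O)[C@](C)(O)/C=C/C#CC1=CC(=O)[C@](C)(O)[C@@H](O)[C@@H]1CO | intermediate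
22 | (7R,8S,8aS)-3-[(1E,3R,4S,5S)-3,4-dihydroxy-3,5-dimethylhept-1-en-1-yl]-7,8-dihydroxy-7-methyl-1,7,8,8a-tetrahydro-6H-isochromen-6-one (CNP0291643.14) | CC[C@H](C)[C@H](O)[C@](C)(O)/C=C/C1=CC2=CC(=O)[C@](C)(O)[C@@H](O)[C@@H]2CO1 | target

**Step count**
Total: 13 steps. Longest linear sequence: 8 steps (steps 1–6, 12, 13); the side-chain branch is steps 7–11 and joins at step 12.

**Three steps most likely to fail, each with a fallback**

Step 12 (the proposed new photochemical coupling). Electron transfer to the iodoenone may be slow, the acetylide may homocouple, or the product dienyne may degrade under light. The fallback is the known ground-state Sonogashira coupling in the dark: Pd(PPh3)4 (5 mol %), CuI (10 mol %), i-Pr2NH, THF, 25 °C, where zerovalent palladium inserts into the C–I bond and the copper acetylide transmetalates, which is standard for β-iodoenones. It sets out from 10 and 19 and comes back to the route at 20; no new compound is made (F0).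

Step 6 (Claisen ring closure on the lactone and regioselective iodination). The base may instead deprotonate C8a and eliminate silanolate, the α-acyloxy ketone enolate may ionize, or the wrong enol oxygen may be iodinated. The fallback joins the fragments before the carbocycle is closed, so the regiochemistry is fixed by the ynone carbonyl. It sets out from 7 (and 19). Enyne 19 is silylated (Et3SiOTf, 2,6-lutidine) to (3E,5R,6S,7S)-5,7-dimethyl-5,6-bis(triethylsilyloxy)non-3-en-1-yne F1. Its lithium acetylide (n-BuLi, THF, −78 °C) opens lactone 7 at the carbonyl to the open-chain hydroxy ynone F2. OsO4 (cat.), NaIO4 and 2,6-lutidine in dioxane–water cleave only the electron-rich isopropenyl group to the methyl ketone F3. Intramolecular aldol condensation of the methyl ketone onto the ynone carbonyl (KOt-Bu, THF, 0 °C) gives the tetrakis(triethylsilyl) enynone F4. HF·pyridine as in step 13 removes all four silyl groups, and the route is rejoined at 21, which is cyclized with DBU to 22. This path bypasses steps 5, 6 and 12.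

Step 3 (hydroxymethylation of the lactone dianion with gaseous formaldehyde). Formaldehyde may oligomerize, add twice, or the adduct may undergo retro-aldol. The fallback replaces the aldol by alkylation with a liquid electrophile and removes the benzyl group before any other alkene is present. It sets out from 5: the same dianion (LiN(i-Pr)2, THF, −78 °C) is alkylated with benzyl chloromethyl ether to (3S,4S,5S)-3-[(benzyloxy)methyl]-4-hydroxy-5-methyl-5-(prop-1-en-2-yl)oxolan-2-one F5, again trans to the C8 alkoxide. Ozonolysis (O3; Me2S) gives (3S,4S,5R)-5-acetyl-3-[(benzyloxy)methyl]-4-hydroxy-5-methyloxolan-2-one F6. Hydrogenolysis (H2, palladium on carbon, EtOAc) gives (3S,4S,5R)-5-acetyl-4-hydroxy-3-(hydroxymethyl)-5-methyloxolan-2-one F7. Bis-silylation (Et3SiOTf, 2,6-lutidine) comes back to the route at 8.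

**Further compounds**
F0 | step 12 | none | none
F1 | step 6 | (3E,5R,6S,7S)-5,7-dimethyl-5,6-bis(triethylsilyloxy)non-3-en-1-yne | CC[C@H](C)[C@H](O[Si](CC)(CC)CC)[C@](C)(O[Si](CC)(CC)CC)/C=C/C#C
F2 | step 6 | open-chain hydroxy ynone (lactone 7 opened at C4a by the acetylide of F1; isopropenyl carbinol at C7) | CC(=C)[C@](C)(O)[C@@H](O[Si](CC)(CC)CC)[C@H](CO[Si](CC)(CC)CC)C(=O)C#C/C=C/[C@@](C)(O[Si](CC)(CC)CC)[C@@H](O[Si](CC)(CC)CC)[C@@H](C)CC
F3 | step 6 | methyl ketone from F2 (isopropenyl cleaved to acetyl) | CC(=O)[C@](C)(O)[C@@H](O[Si](CC)(CC)CC)[C@H](CO[Si](CC)(CC)CC)C(=O)C#C/C=C/[C@@](C)(O[Si](CC)(CC)CC)[C@@H](O[Si](CC)(CC)CC)[C@@H](C)CC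
F4 | step 6 | tetrakis(triethylsilyl) ether of 21 (C7 hydroxyl free) | CC[C@H](C)[C@H](O[Si](CC)(CC)CC)[C@](C)(O[Si](CC)(CC)CC)/C=C/C#CC1=CC(=O)[C@](C)(O)[C@@H](O[Si](CC)(CC)CC)[C@@H]1CO[Si](CC)(CC)CC
F5 | step 3 | (3S,4S,5S)-3-[(benzyloxy)methyl]-4-hydroxy-5-methyl-5-(prop-1-en-2-yl)oxolan-2-one | CC(=C)[C@]1(C)OC(=O)[C@@H](COCc2ccccc2)[C@@H]1O
F6 | step 3 | (3S,4S,5R)-5-acetyl-3-[(benzyloxy)methyl]-4-hydroxy-5-methyloxolan-2-one | CC(=O)[C@]1(C)OC(=O)[C@@H](COCc2ccccc2)[C@@H]1O
F7 | step 3 | (3S,4S,5R)-5-acetyl-4-hydroxy-3-(hydroxymethyl)-5-methyloxolan-2-one | CC(=O)[C@]1(C)OC(=O)[C@@H](CO)[C@@H]1O
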